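**Plan**
- Retrosynthesis: the C6 veratrate, the 8,9-epoxide oxygen, the C4–isopropyl bond and the C8 methyl group are removed first. Ring B is then cut at C1–C5 and C9–C10 after the C5–C9 bond has been re-formed (reverse of a retro-aldol), which leads back to a cyclopentane-1,3-dione enol benzoate with a 2-methylallyl-terminated chain on C5.
- Enabling feature: in ring B, C6 and C9 both carry oxygen, 1,4 to each other across C7–C8, and C5 sits between C6 and C1. Ring B is therefore a cyclopentane-1,3-dione (C5–C6–C7–C8–C9) that has taken up the two alkene carbons C1 and C10.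
- Forward, first part: C4–C5 is made by Morita–Baylis–Hillman coupling of cyclopentenone with 4-methylpent-4-enal, C9 is oxygenated and the dione fixed as its enol benzoate. Irradiation closes ring A and a cyclobutane; methanolysis and retro-aldol merge cyclobutane and cyclopentanone into ring B.
- Forward, second part: C6 is reduced, C8 methylenated and the C9 ketone converted into the 8,9-ene, C4 is oxidised and isopropylated, the alkene is epoxidised and O6 acylated.
- Stereochemistry: C4 (S, catalyst control in step 1) sets C1 by allylic strain in the photocycloaddition. C5 follows by equilibration to the trans fusion, C6 by hydride delivery from O4, the final C4 by Grignard attack anti to C6, and C8/C9 by epoxidation directed by the C6 hydroxyl.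

Key step: step 7

Numbering: daucane numbering throughout (ring A = C1–C5; ring B = C5–C6–C7–C8–C9–C10–C1); β is the face of the C1 methyl group.
Remark: 4-methylpent-4-enal (2) is taken as a catalogue aldehyde; the sense of induction of the binaphthol in step 1 is assumed, and its antipode is used if the carbinol proves to be R.

**Step 1**
Reactants: 1 cyclopent-2-en-1-one; 2 4-methylpent-4-enal
Product: 3 (S)-2-(1-hydroxy-4-methylpent-4-en-1-yl)cyclopent-2-en-1-one
Conditions: PEt3, (R)-3,3'-bis(3,5-dimethylphenyl)-5,5',6,6',7,7',8,8'-octahydro-1,1'-bi-2-naphthol (10 mol%), THF, −10 °C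
Reagents that add atoms: none
Why: Morita–Baylis–Hillman reaction in which the phosphine adds to C9, the enolate attacks the aldehyde through C5 and the phosphine is expelled again, the chiral binaphthol being hydrogen-bonded to the enolate so that one aldehyde face reacts and C4 is set as S.

**Step 2**
Reactants: 3 (S)-2-(1-hydroxy-4-methylpent-4-en-1-yl)cyclopent-2-en-1-one
Product: 4 (S)-2-[1-(tert-butyldimethylsilyloxy)-4-methylpent-4-en-1-yl]cyclopent-2-en-1-one
Conditions: TBSCl, imidazole, DMF, 20 °C
Reagents that add atoms: tert-butyldimethylsilyl chloride, CC(C)(C)[Si](C)(C)Cl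
Why: Standard silylation of a secondary alcohol, giving an ether that cannot take part in acyl transfer and that is the large group biasing the C4–C5 rotamer in step 7.

**Step 3**
Reactants: 4 (S)-2-[1-(tert-butyldimethylsilyloxy)-4-methylpent-4-en-1-yl]cyclopent-2-en-1-one
Product: 5 2,3-epoxide of 4 (both cis-epoxide diastereomers, carried on together)
Conditions: 30% H2O2, NaOH (cat.), MeOH, 0 °C
Reagents that add atoms: hydrogen peroxide, OO
Why: Weitz–Scheffer nucleophilic epoxidation, in which hydroperoxide adds to the electron-poor C9 and closes on C5 while the electron-rich 1,1-disubstituted alkene is left alone; the new centres need no control because C5 and C9 become trigonal again.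

**Step 4**
Reactants: 5 2,3-epoxide of 4
Product: 6 3-hydroxy-2-[(S)-1-(tert-butyldimethylsilyloxy)-4-methylpent-4-en-1-yl]cyclopentan-1-one (mixture at the two ring centres)
Conditions: SmI2 (2.2 equiv), THF–MeOH, −90 °C
Reagents that add atoms: none
Why: Single-electron reductive opening of an α,β-epoxy ketone, the ketyl ejecting the α-oxygen (C5–O cleavage) and the samarium enolate being protonated by methanol at low temperature before the C4 silyloxy group can leave.

**Step 5**
Reactants: 6 3-hydroxy-2-[(S)-1-(tert-butyldimethylsilyloxy)-4-methylpent-4-en-1-yl]cyclopentan-1-one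
Product: 7 2-[(S)-1-(tert-butyldimethylsilyloxy)-4-methylpent-4-en-1-yl]cyclopentane-1,3-dione (largely enolised)
Conditions: Dess–Martin periodinane, pyridine, CH2Cl2, 0 °C
Reagents that add atoms: none
Why: Dess–Martin oxidation of a β-hydroxy ketone to the 1,3-dione under buffered conditions, the crude dione being used at once because its acidic enol could expel silanol.

**Step 6**
Reactants: 7 2-[(S)-1-(tert-butyldimethylsilyloxy)-4-methylpent-4-en-1-yl]cyclopentane-1,3-dione; 8 benzoyl chloride
Product: 9 2-[(S)-1-(tert-butyldimethylsilyloxy)-4-methylpent-4-en-1-yl]-3-oxocyclopent-1-en-1-yl benzoate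
Conditions: Et3N, DMAP (cat.), CH2Cl2, 0 °C
Reagents that add atoms: none
Why: O-acylation of the enolate of a symmetrical 2-substituted 1,3-dione, which can give only one enol benzoate and removes the acidic enol hydrogen.

**Step 7**
Reactants: 9 2-[(S)-1-(tert-butyldimethylsilyloxy)-4-methylpent-4-en-1-yl]-3-oxocyclopent-1-en-1-yl benzoate
Product: 12 (1R,4S,5R)-4-(tert-butyldimethylsilyloxy)-1-methyl-trans-bicyclo[5.3.0]decane-6,9-dione, via photoadduct benzoate 10 (not isolated), via cyclobutanol 11 (not isolated)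
Conditions: hν (350 nm, Pyrex), degassed MeCN (5 mM), 5 °C; then NaOMe (0.3 equiv), MeOH, 0 → 20 °C
Reagents that add atoms: none
Why: Excitation of the enone and intersystem crossing give the triplet, whose α-carbon C5 bonds to the internal alkene carbon C1 (ring A by 5-exo closure, the 1,5-closure of a 1,6-diene), and the 1,4-diradical at C9 and C10 then collapses to the cyclobutane, giving the straight adduct 10 and not the crossed one. Catalytic methoxide transesterifies the tertiary benzoate and the cyclobutanolate of 11 undergoes strain-driven retro-aldol cleavage of C5–C9, so that ring B arises by fragmentation of the fused cyclobutane and cyclopentanone and not by a closure of its own. The closest known reaction type is the intramolecular de Mayo reaction of 2-(pent-4-enyl)cyclopentane-1,3-dione enol esters to hydroazulenediones. C1 is controlled by C4: allylic 1,3-strain against the cis benzoyloxy group on C9 holds the C4–H bond in the enone plane, the silyloxy group and the C3 chain lie on opposite faces, and the alkene is delivered on the face of the chain, which for (S)-C4 gives (R)-C1, while the C5 and C9 centres of 10 are fixed by the obligatory cis fusions and are lost again. C5 of 12 is set when the released C5 enolate is protonated and equilibrated by the methoxide to the trans-fused ketone with H-5 anti to the C1 methyl group. The step needs face selectivity (a minor adduct is a diastereomer and is removed by chromatography, so enantiomeric purity stays that of C4), 1,5- over 1,6-closure (secured by the three-atom tether) and protonation of the C5 enolate faster than loss of the C4 silanolate (secured by the protic medium, catalytic base and low temperature).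

**Step 8**
Reactants: 12 (1R,4S,5R)-4-(tert-butyldimethylsilyloxy)-1-methyl-trans-bicyclo[5.3.0]decane-6,9-dione
Product: 13 4β-hydroxy-1β-methyl-5α-H-bicyclo[5.3.0]decane-6,9-dione
Conditions: HF·pyridine, THF, 0 → 20 °C
Reagents that add atoms: none
Why: Acidic fluoride desilylation, which frees the C4 hydroxyl without forming the C5 enolate, so that dehydration and retro-aldol opening of ring A should not intervene.

**Step 9**
Reactants: 13 4β-hydroxy-1β-methyl-5α-H-bicyclo[5.3.0]decane-6,9-dione; 14 benzaldehyde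
Product: 15 4β-benzoyloxy-6α-hydroxy-1β-methyl-5α-H-bicyclo[5.3.0]decan-9-one
Conditions: SmI2 (0.3 equiv), PhCHO (5 equiv), THF, −10 °C
Reagents that add atoms: none
Why: Evans–Tishchenko reduction, in which the samarium-bound hemiacetal of O4 and benzaldehyde passes hydride to C6 through a six-membered chair with C7 equatorial, giving the 1,3-anti (6S) alcohol, leaving the C9 ketone (no β-hydroxyl) untouched and marking O4 as its benzoate.

**Step 10**
Reactants: 15 4β-benzoyloxy-6α-hydroxy-1β-methyl-5α-H-bicyclo[5.3.0]decan-9-one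
Product: 16 4β-benzoyloxy-6α-(tert-butyldimethylsilyloxy)-1β-methyl-5α-H-bicyclo[5.3.0]decan-9-one
Conditions: TBSOTf, 2,6-lutidine, CH2Cl2, −78 °C
Reagents that add atoms: tert-butyldimethylsilyl trifluoromethanesulfonate, CC(C)(C)[Si](C)(C)OS(=O)(=O)C(F)(F)F
Why: Silyl triflate silylation of a hindered secondary alcohol, which at low temperature is faster than enol silylation of the C9 ketone.

**Step 11**
Reactants: 16 4β-benzoyloxy-6α-(tert-butyldimethylsilyloxy)-1β-methyl-5α-H-bicyclo[5.3.0]decan-9-one
Product: 19 C8-methylene ketone, via Mannich base 17 (not isolated), via ammonium iodide 18 (not isolated)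
Conditions: LiN(iPr)2, THF, −78 °C; CH2=NMe2+ I−, −78 → 20 °C; MeI, MeOH; aq. NaHCO3, CH2Cl2
Reagents that add atoms: N,N-dimethylmethyleneiminium iodide, C=[N+](C)C.[I-]
Why: Kinetic deprotonation takes a C8 hydrogen because C10 is neopentylic (next to quaternary C1), and Mannich reaction of the enolate, quaternisation and E1cB elimination of trimethylamine give the α-methylene ketone.

**Step 12**
Reactants: 19 C8-methylene ketone
Product: 21 enol triflate, via lithium enolate 20 (not isolated)
Conditions: LiBH(sBu)3, THF, −78 °C; then PhNTf2, −78 → 0 °C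
Reagents that add atoms: N-phenylbis(trifluoromethanesulfonimide), O=S(=O)(N(c1ccccc1)S(=O)(=O)C(F)(F)F)C(F)(F)F
Why: Conjugate hydride addition to the unhindered exocyclic enone makes the C8–C9 enolate regiospecifically (the methylene carbon becomes the C8 methyl group) and O-sulfonylation fixes it as the tetrasubstituted enol triflate.

**Step 13**
Reactants: 21 enol triflate
Product: 22 4β-benzoyloxy-6α-(tert-butyldimethylsilyloxy)-1β,8-dimethyl-5α-H-bicyclo[5.3.0]dec-8-ene
Conditions: Pd(OAc)2 (5 mol%), PPh3, Bu3N, HCO2H, DMF, 60 °C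
Reagents that add atoms: none
Why: Palladium-catalysed formate reduction of an enol triflate (oxidative addition, formate exchange, loss of CO2, reductive elimination) replaces the triflate by hydrogen with the double bond held at C8–C9.

**Step 14**
Reactants: 22 4β-benzoyloxy-6α-(tert-butyldimethylsilyloxy)-1β,8-dimethyl-5α-H-bicyclo[5.3.0]dec-8-ene
Product: 23 6α-(tert-butyldimethylsilyloxy)-1β,8-dimethyl-5α-H-bicyclo[5.3.0]dec-8-en-4β-ol
Conditions: iBu2AlH, CH2Cl2, −78 °C
Reagents that add atoms: none
Why: Reductive cleavage of the benzoate by the aluminium hydride frees the C4 alcohol, the silyl ether and the trisubstituted alkene being inert.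

**Step 15**
Reactants: 23 6α-(tert-butyldimethylsilyloxy)-1β,8-dimethyl-5α-H-bicyclo[5.3.0]dec-8-en-4β-ol
Product: 24 6α-(tert-butyldimethylsilyloxy)-1β,8-dimethyl-5α-H-bicyclo[5.3.0]dec-8-en-4-one
Conditions: Dess–Martin periodinane, NaHCO3, CH2Cl2, 0 °C
Reagents that add atoms: none
Why: Dess–Martin oxidation under buffered neutral conditions gives the C4 ketone without enolising C5, which now lies between the carbonyl and the carbon bearing the C6 silyl ether.

**Step 16**
Reactants: 24 6α-(tert-butyldimethylsilyloxy)-1β,8-dimethyl-5α-H-bicyclo[5.3.0]dec-8-en-4-one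
Product: 25 6-O-(tert-butyldimethylsilyl)jaeschkeanadiol (4β-hydroxy-4α-isopropyl)
Conditions: iPrMgCl, LaCl3·2LiCl, THF, −20 → 0 °C
Reagents that add atoms: isopropylmagnesium chloride, CC(C)[Mg]Cl
Why: Lanthanum-promoted Grignard 1,2-addition, which suppresses enolisation and β-hydride reduction, the nucleophile reaching C4 from the α face anti to the C6 branch on C5 and to the C1 methyl group, so that the hydroxyl ends up β (4R).

**Step 17**
Reactants: 25 6-O-(tert-butyldimethylsilyl)jaeschkeanadiol
Product: 26 jaeschkeanadiol, (1R,4R,5S,6S)-dauc-8-ene-4,6-diol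
Conditions: Bu4NF, THF, 20 → 45 °C
Reagents that add atoms: none
Why: Fluoride desilylation of the secondary silyl ether, to which the tertiary alcohol and the alkene are inert.

**Step 18**
Reactants: 26 jaeschkeanadiol
Product: 27 8α,9α-epoxyjaeschkeanadiol
Conditions: VO(acac)2 (5 mol%), tBuOOH, 2,6-lutidine (cat.), CH2Cl2, 0 → 20 °C
Reagents that add atoms: tert-butyl hydroperoxide, CC(C)(C)OO
Why: Vanadium-catalysed hydroxyl-directed epoxidation, the peroxide bound to vanadium on the homoallylic 6α-hydroxyl being delivered to the α face of C8=C9, which sets C8 (R) and C9 (S) syn to O6.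

**Step 19**
Reactants: 27 8α,9α-epoxyjaeschkeanadiol; 28 3,4-dimethoxybenzoyl chloride
Product: 29 CNP0251065.1, 8α,9α-epoxyjaeschkeanadiol 6-O-(3,4-dimethoxybenzoate)
Conditions: Et3N, DMAP, CH2Cl2, 20 °C
Reagents that add atoms: none
Why: DMAP-catalysed acylation, which takes the secondary C6 hydroxyl in preference to the tertiary C4 hydroxyl and, being basic, leaves the epoxide intact.

**Compound list**
1 | cyclopent-2-en-1-one | O=C1C=CCC1 | starting material
2 | 4-methylpent-4-enal | CC(=C)CCC=O | starting material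
3 | (S)-2-(1-hydroxy-4-methylpent-4-en-1-yl)cyclopent-2-en-1-one | O=C1CCC=C1[C@@H](O)CCC(C)=C | intermediate
4 | (S)-2-[1-(tert-butyldimethylsilyloxy)-4-methylpent-4-en-1-yl]cyclopent-2-en-1-one | O=C1CCC=C1[C@@H](O[Si](C)(C)C(C)(C)C)CCC(C)=C | intermediate
5 | 1-[(S)-1-(tert-butyldimethylsilyloxy)-4-methylpent-4-en-1-yl]-6-oxabicyclo[3.1.0]hexan-2-one (both epoxide diastereomers) | O=C1CCC2OC12[C@@H](O[Si](C)(C)C(C)(C)C)CCC(C)=C | intermediate
6 | 3-hydroxy-2-[(S)-1-(tert-butyldimethylsilyloxy)-4-methylpent-4-en-1-yl]cyclopentan-1-one (mixture at the two ring centres) | O=C1CCC(O)C1[C@@H](O[Si](C)(C)C(C)(C)C)CCC(C)=C | intermediate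
7 | 2-[(S)-1-(tert-butyldimethylsilyloxy)-4-methylpent-4-en-1-yl]cyclopentane-1,3-dione (drawn as diketone, largely enol) | O=C1CCC(=O)C1[C@@H](O[Si](C)(C)C(C)(C)C)CCC(C)=C | intermediate
8 | benzoyl chloride | O=C(Cl)c1ccccc1 | starting material
9 | 2-[(S)-1-(tert-butyldimethylsilyloxy)-4-methylpent-4-en-1-yl]-3-oxocyclopent-1-en-1-yl benzoate | O=C1CCC(OC(=O)c2ccccc2)=C1[C@@H](O[Si](C)(C)C(C)(C)C)CCC(C)=C | intermediate
10 | photoadduct, 2-(tert-butyldimethylsilyloxy)-5-methyl-10-oxotricyclo[5.3.0.0(1,5)]decan-7-yl benzoate; cyclobutane C5–C9–C10–C1 cis-fused to both five-membered rings, silyloxy group anti to the cyclobutane on ring A | O=C1CC[C@]2(OC(=O)c3ccccc3)C[C@@]3(C)CC[C@H](O[Si](C)(C)C(C)(C)C)[C@@]123 | intermediate (not isolated)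
11 | tertiary cyclobutanol corresponding to 10 | O=C1CC[C@]2(O)C[C@@]3(C)CC[C@H](O[Si](C)(C)C(C)(C)C)[C@@]123 | intermediate (not isolated)
12 | (1R,4S,5R)-4-(tert-butyldimethylsilyloxy)-1-methyl-trans-bicyclo[5.3.0]decane-6,9-dione (1β-methyl, 5α-H, 4β-silyloxy) | O=C1CCC(=O)C[C@@]2(C)CC[C@H](O[Si](C)(C)C(C)(C)C)[C@H]12 | intermediate
13 | 4β-hydroxy-1β-methyl-5α-H-bicyclo[5.3.0]decane-6,9-dione | O=C1CCC(=O)C[C@@]2(C)CC[C@H](O)[C@H]12 | intermediate
14 | benzaldehyde | O=Cc1ccccc1 | starting material
15 | 4β-benzoyloxy-6α-hydroxy-1β-methyl-5α-H-bicyclo[5.3.0]decan-9-one | O[C@H]1CCC(=O)C[C@@]2(C)CC[C@H](OC(=O)c3ccccc3)[C@H]12 | intermediate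
16 | 4β-benzoyloxy-6α-(tert-butyldimethylsilyloxy)-1β-methyl-5α-H-bicyclo[5.3.0]decan-9-one | CC(C)(C)[Si](C)(C)O[C@H]1CCC(=O)C[C@@]2(C)CC[C@H](OC(=O)c3ccccc3)[C@H]12 | intermediate
17 | Mannich base, 8-(dimethylaminomethyl) derivative of 16 (C8 unassigned) | CC(C)(C)[Si](C)(C)O[C@H]1CC(CN(C)C)C(=O)C[C@@]2(C)CC[C@H](OC(=O)c3ccccc3)[C@H]12 | intermediate (not isolated)
18 | trimethylammonium iodide of 17 | CC(C)(C)[Si](C)(C)O[C@H]1CC(C[N+](C)(C)C)C(=O)C[C@@]2(C)CC[C@H](OC(=O)c3ccccc3)[C@H]12.[I-] | intermediate (not isolated)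
19 | 4β-benzoyloxy-6α-(tert-butyldimethylsilyloxy)-1β-methyl-8-methylene-5α-H-bicyclo[5.3.0]decan-9-one | CC(C)(C)[Si](C)(C)O[C@H]1CC(=C)C(=O)C[C@@]2(C)CC[C@H](OC(=O)c3ccccc3)[C@H]12 | intermediate
20 | lithium C8–C9 enolate of the 8-methyl-9-ketone | CC(C)(C)[Si](C)(C)O[C@H]1CC(C)=C([O-])C[C@@]2(C)CC[C@H](OC(=O)c3ccccc3)[C@H]12.[Li+] | intermediate (not isolated)
21 | 4β-benzoyloxy-6α-(tert-butyldimethylsilyloxy)-1β,8-dimethyl-5α-H-bicyclo[5.3.0]dec-8-en-9-yl triflate | CC(C)(C)[Si](C)(C)O[C@H]1CC(C)=C(OS(=O)(=O)C(F)(F)F)C[C@@]2(C)CC[C@H](OC(=O)c3ccccc3)[C@H]12 | intermediate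
22 | 4β-benzoyloxy-6α-(tert-butyldimethylsilyloxy)-1β,8-dimethyl-5α-H-bicyclo[5.3.0]dec-8-ene | CC(C)(C)[Si](C)(C)O[C@H]1CC(C)=CC[C@@]2(C)CC[C@H](OC(=O)c3ccccc3)[C@H]12 | intermediate
23 | 6α-(tert-butyldimethylsilyloxy)-1β,8-dimethyl-5α-H-bicyclo[5.3.0]dec-8-en-4β-ol | CC(C)(C)[Si](C)(C)O[C@H]1CC(C)=CC[C@@]2(C)CC[C@H](O)[C@H]12 | intermediate
24 | 6α-(tert-butyldimethylsilyloxy)-1β,8-dimethyl-5α-H-bicyclo[5.3.0]dec-8-en-4-one | CC(C)(C)[Si](C)(C)O[C@H]1CC(C)=CC[C@@]2(C)CCC(=O)[C@H]12 | intermediate
25 | 6-O-(tert-butyldimethylsilyl)jaeschkeanadiol (4β-hydroxy, 4α-isopropyl) | CC(C)(C)[Si](C)(C)O[C@H]1CC(C)=CC[C@@]2(C)CC[C@@](O)(C(C)C)[C@H]12 | intermediate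
26 | jaeschkeanadiol, (1R,4R,5S,6S)-dauc-8-ene-4,6-diol | O[C@H]1CC(C)=CC[C@@]2(C)CC[C@@](O)(C(C)C)[C@H]12 | intermediate
27 | 8α,9α-epoxyjaeschkeanadiol | O[C@H]1C[C@@]2(C)O[C@H]2C[C@@]2(C)CC[C@@](O)(C(C)C)[C@H]12 | intermediate
28 | 3,4-dimethoxybenzoyl chloride | COc1ccc(cc1OC)C(Cl)=O | starting material
29 | CNP0251065.1, (1R,4R,5S,6S,8R,9S)-8,9-epoxy-4-hydroxydaucan-6-yl 3,4-dimethoxybenzoate | COc1ccc(C(=O)O[C@H]2C[C@@]3(C)O[C@H]3C[C@@]3(C)CC[C@@](O)(C(C)C)[C@H]23)cc1OC | target

**Step count and risks**
Total: 19 steps. Longest linear sequence: 19 steps (from 1 and 2).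

Step 7. The C5 enolate released by the retro-aldol may expel the C4 silanolate (E1cB) or be protonated to the cis-fused epimer under the basic methanolysis, and the relay from C4 to C1 may be incomplete. The fallback sets out from dione 7: ClCO2Bn and Et3N give the enol benzyl carbonate F1, irradiation as in step 7 gives the photoadduct carbonate F2 (a minor face isomer is separated here), and hydrogenolysis (H2, Pd/C, EtOAc) frees cyclobutanol 11 without base, which fragments to the dione; the route is rejoined at 12.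

Step 1. The enantioselectivity or conversion may be poor, because cyclopentenone and an enolisable aliphatic aldehyde are a demanding pair for the phosphine/chiral Brønsted acid system. The fallback sets out from aldehyde 2: 6-bromo-1,4-dioxaspiro[4.4]non-6-ene (the catalogue ethylene ketal of 2-bromocyclopent-2-enone) is lithiated (n-BuLi, THF, −78 °C) and added to 2 to give the racemic ketal carbinol F3, Dess–Martin oxidation gives the alkenyl ketone F4, reduction with the (R)-Me-CBS oxazaborolidine and BH3·SMe2 (alkenyl as the large group) gives the (S)-alcohol F5, TBSCl and imidazole give the silyl ether F6, and mild acid (oxalic acid on wet silica) removes the ketal; the route is rejoined at 4.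

Step 16. Enolisation toward C5, followed by loss of the C6 silanolate or epimerisation of the ring fusion, and β-hydride reduction may outrun addition of the branched Grignard reagent to the hindered ketone. The fallback sets out from ketone 24: CH2=C(CH3)MgBr with CeCl3 (THF, −78 °C), an sp2 nucleophile without β-hydrogen, gives the isopropenyl carbinol F7, and hydrogenation with RhCl(PPh3)3 saturates the 1,1-disubstituted alkene in preference to the trisubstituted ring alkene; the route is rejoined at 25.

**Further compounds**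
F1 | step 7 | benzyl 2-[(S)-1-(tert-butyldimethylsilyloxy)-4-methylpent-4-en-1-yl]-3-oxocyclopent-1-en-1-yl carbonate | O=C1CCC(OC(=O)OCc2ccccc2)=C1[C@@H](O[Si](C)(C)C(C)(C)C)CCC(C)=C
F2 | step 7 | photoadduct benzyl carbonate (as 10, with OCO2Bn on C9) | O=C1CC[C@]2(OC(=O)OCc3ccccc3)C[C@@]3(C)CC[C@H](O[Si](C)(C)C(C)(C)C)[C@@]123
F3 | step 1 | racemic 1-(1,4-dioxaspiro[4.4]non-6-en-6-yl)-4-methylpent-4-en-1-ol | CC(=C)CCC(O)C1=CCCC12OCCO2
F4 | step 1 | 1-(1,4-dioxaspiro[4.4]non-6-en-6-yl)-4-methylpent-4-en-1-one | CC(=C)CCC(=O)C1=CCCC12OCCO2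
F5 | step 1 | (S)-1-(1,4-dioxaspiro[4.4]non-6-en-6-yl)-4-methylpent-4-en-1-ol | CC(=C)CC[C@H](O)C1=CCCC12OCCO2
F6 | step 1 | tert-butyldimethylsilyl ether of F5 | CC(=C)CC[C@H](O[Si](C)(C)C(C)(C)C)C1=CCCC12OCCO2
F7 | step 16 | 6α-(tert-butyldimethylsilyloxy)-4α-isopropenyl-1β,8-dimethyl-5α-H-bicyclo[5.3.0]dec-8-en-4β-ol | CC(C)(C)[Si](C)(C)O[C@H]1CC(C)=CC[C@@]2(C)CC[C@@](O)(C(C)=C)[C@H]12
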